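The 2-acylpyrrole is read as a contracted pyridine: N1, pyrrole carbons C2–C5 and the exocyclic carbonyl carbon are together the six ring atoms of a 2,6-disubstituted pyridine N-oxide. On irradiation the oxide oxygen moves to the alkyl-bearing α-carbon, that carbon leaves the ring as the side-chain C=O, and nitrogen bonds to the neighbouring carbon. The pyrrole ring, its N1–C2 bond and the ketone therefore arise in one operation with every carbon already in place. The precursor is 2-(15-methylhexadecyl)-6-(triisopropylsilyloxymethyl)pyridine N-oxide, made by alkylating a laterally lithiated picolyl alcohol with an iso-branched C16 bromide; fluoride finally uncovers the hydroxymethyl group.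

Key step: step 5

Remark on the chemistry: the primary alcohol is carried as a triisopropylsilyl ether, not as an ester, because a pyrrol-2-ylmethyl ester can ionise to an azafulvene and be solvolysed, whereas the silyl ether is inert to light, divalent copper and methanol and is removed by fluoride; the regioisomeric acylpyrrole from oxygen transfer to the other α-carbon is assumed to form as well and to be separable on silica.

Step 1
Reactants: 1 isobutylmagnesium bromide; 2 1,12-dibromododecane
Product: 3 1-bromo-14-methylpentadecane
Conditions: Li2CuCl4 (3 mol %), THF, −10 to 0 °C; 1 added slowly to 2 (3 equiv)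
Reagents that add atoms: none
Why: Copper-catalysed cross-coupling of a primary alkyl Grignard reagent with a primary alkyl bromide (Kochi-type coupling) is reliable, and the excess of 2 should hold the reaction at mono-substitution, leaving a monobromide that differs enough in polarity from 2 and from the doubly coupled hydrocarbon to be separated on silica.

Step 2
Reactants: 4 (6-methylpyridin-2-yl)methanol; 3 1-bromo-14-methylpentadecane
Product: 7 [6-(15-methylhexadecyl)pyridin-2-yl]methanol, via dilithio dianion 5 (not isolated), via lithium alkoxide 6 (not isolated)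
Conditions: LiN(iPr)2 (2.2 equiv), THF, −78 to 0 °C; then 3 (0.9 equiv), −78 °C to rt; then H2O
Reagents that add atoms: none
Why: The first equivalent of base forms the lithium alkoxide and the second removes a proton from the 6-methyl group (lateral lithiation to an aza-allyl anion), and the carbon terminus of dianion 5 should displace bromide from the unhindered primary bromide 3 (SN2 alkylation of a picolyl anion) much faster than the lithium alkoxide, so no protecting group is needed.

Step 3
Reactants: 7 [6-(15-methylhexadecyl)pyridin-2-yl]methanol
Product: 8 2-(15-methylhexadecyl)-6-({[tri(propan-2-yl)silyl]oxy}methyl)pyridine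
Conditions: TIPSCl (1.2 equiv), imidazole (2.5 equiv), DMF/CH2Cl2, rt
Reagents that add atoms: triisopropylsilyl chloride, CC(C)[Si](Cl)(C(C)C)C(C)C
Why: Silyl ether formation on a primary alcohol with a silyl chloride and imidazole is routine, and the triisopropylsilyl group is chosen because it is transparent at 254 nm, bulky next to C6 and stable to peracid, divalent copper and methanol.

Step 4
Reactants: 8 2-(15-methylhexadecyl)-6-({[tri(propan-2-yl)silyl]oxy}methyl)pyridine
Product: 9 2-(15-methylhexadecyl)-6-({[tri(propan-2-yl)silyl]oxy}methyl)pyridine 1-oxide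
Conditions: mCPBA (1.2 equiv), CH2Cl2, 0 °C to rt
Reagents that add atoms: m-chloroperoxybenzoic acid, OOC(=O)c1cccc(Cl)c1
Why: Peracid N-oxidation of a 2,6-dialkylpyridine is standard, and neither the silyl ether nor the saturated chain is touched by the peracid.

Step 5
Reactants: 9 2-(15-methylhexadecyl)-6-({[tri(propan-2-yl)silyl]oxy}methyl)pyridine 1-oxide
Product: 14 16-methyl-1-[5-({[tri(propan-2-yl)silyl]oxy}methyl)-1H-pyrrol-2-yl]heptadecan-1-one, via bicyclic oxaziridine 10 (not isolated), via 1,2-oxazepine 11 (not isolated), via 2H-azirine 12 (not isolated), via 2H-pyrrole 13 (not isolated)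
Conditions: hν (254 nm, low-pressure Hg lamp, quartz), CuSO4·5H2O (2 equiv), degassed MeOH–MeCN 1:1 (5 mM), 15 °C, stopped before full conversion
Reagents that add atoms: none
Why: Excitation of the N-oxide chromophore of 9 should close an oxaziridine across N1 and the alkyl-bearing C2 (10), which opens by a six-electron electrocyclic ring expansion to 1,2-oxazepine 11; N–O cleavage then turns the former C2 into the ketone carbon and leaves an acyl dienyl nitrene, drawn as its 2H-azirine valence isomer 12. The nitrene, held by divalent copper, should close by a five-atom, six-electron electrocyclisation in which nitrogen bonds to the former C3 (the one ring formed, five-membered, by N–C bond formation), and the resulting 2H-pyrrole 13 aromatises by a hydrogen shift to 14. The closest known reaction type is the copper-assisted photoisomerisation of pyridine N-oxides to 2-formyl- and 2-acylpyrroles, for instance of 2,6-dimethylpyridine N-oxide to 2-acetyl-5-methylpyrrole. No stereocentre is formed. The step needs site selectivity between the two α-carbons: oxygen has to go to C2 and not to C6, and the substrate secures this only in part, through the bulk of the triisopropylsilyloxymethyl arm at C6, while the silyloxy oxygen keeps the electronic difference between the two α-carbons small, so the isomeric 5-alkyl-2-(silyloxyacetyl)pyrrole is expected as a by-product to be removed on silica. The silyl ether does not absorb at 254 nm and cannot ionise, the copper salt is used in excess to intercept the nitrene before it opens to unsaturated nitriles, and irradiation is stopped early because the acylpyrrole itself absorbs near 290 nm.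

Step 6
Reactants: 14 16-methyl-1-[5-({[tri(propan-2-yl)silyl]oxy}methyl)-1H-pyrrol-2-yl]heptadecan-1-one
Product: 15 1-[5-(hydroxymethyl)-1H-pyrrol-2-yl]-16-methylheptadecan-1-one
Conditions: Bu4NF (1.2 equiv), AcOH (1.2 equiv), THF, 0 °C to rt
Reagents that add atoms: none
Why: Fluoride-mediated desilylation of a primary triisopropylsilyl ether, buffered with acetic acid, should release the alcohol without exposing the hydroxymethylpyrrole to acid or strong base, and the ketone and the N–H are untouched.

Compound list
1 | isobutylmagnesium bromide | CC(C)C[Mg]Br | starting material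
2 | 1,12-dibromododecane | BrCCCCCCCCCCCCBr | starting material
3 | 1-bromo-14-methylpentadecane | CC(C)CCCCCCCCCCCCCBr | intermediate
4 | (6-methylpyridin-2-yl)methanol | Cc1cccc(CO)n1 | starting material
5 | lithium [6-(lithiomethyl)pyridin-2-yl]methanolate (C,O-dilithio dianion of 4) | [Li]Cc1cccc(CO[Li])n1 | intermediate (not isolated)
6 | lithium [6-(15-methylhexadecyl)pyridin-2-yl]methanolate | CC(C)CCCCCCCCCCCCCCc1cccc(CO[Li])n1 | intermediate (not isolated)
7 | [6-(15-methylhexadecyl)pyridin-2-yl]methanol | CC(C)CCCCCCCCCCCCCCc1cccc(CO)n1 | intermediate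
8 | 2-(15-methylhexadecyl)-6-({[tri(propan-2-yl)silyl]oxy}methyl)pyridine | CC(C)CCCCCCCCCCCCCCc1cccc(CO[Si](C(C)C)(C(C)C)C(C)C)n1 | intermediate
9 | 2-(15-methylhexadecyl)-6-({[tri(propan-2-yl)silyl]oxy}methyl)pyridine 1-oxide | CC(C)CCCCCCCCCCCCCCc1cccc(CO[Si](C(C)C)(C(C)C)C(C)C)[n+]1[O-] | intermediate
10 | 6-(15-methylhexadecyl)-2-({[tri(propan-2-yl)silyl]oxy}methyl)-7-oxa-1-azabicyclo[4.1.0]hepta-2,4-diene (racemic) | CC(C)CCCCCCCCCCCCCCC12C=CC=C(CO[Si](C(C)C)(C(C)C)C(C)C)N1O2 | intermediate (not isolated)
11 | 7-(15-methylhexadecyl)-3-({[tri(propan-2-yl)silyl]oxy}methyl)-1,2-oxazepine | CC(C)CCCCCCCCCCCCCCC1=CC=CC(CO[Si](C(C)C)(C(C)C)C(C)C)=NO1 | intermediate (not isolated)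
12 | (1Z)-18-methyl-1-[3-({[tri(propan-2-yl)silyl]oxy}methyl)-2H-azirin-2-yl]nonadec-1-en-3-one (racemic; closed-shell valence isomer of the acyl dienyl nitrene) | CC(C)CCCCCCCCCCCCCCC(=O)/C=C\C1N=C1CO[Si](C(C)C)(C(C)C)C(C)C | intermediate (not isolated)
13 | 16-methyl-1-[5-({[tri(propan-2-yl)silyl]oxy}methyl)-2H-pyrrol-2-yl]heptadecan-1-one (racemic) | CC(C)CCCCCCCCCCCCCCC(=O)C1C=CC(CO[Si](C(C)C)(C(C)C)C(C)C)=N1 | intermediate (not isolated)
14 | 16-methyl-1-[5-({[tri(propan-2-yl)silyl]oxy}methyl)-1H-pyrrol-2-yl]heptadecan-1-one | CC(C)CCCCCCCCCCCCCCC(=O)c1ccc(CO[Si](C(C)C)(C(C)C)C(C)C)[nH]1 | intermediate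
15 | 1-[5-(hydroxymethyl)-1H-pyrrol-2-yl]-16-methylheptadecan-1-one | CC(C)CCCCCCCCCCCCCCC(=O)c1ccc(CO)[nH]1 | target

Total step count: 6
Longest linear sequence: 6 steps (1 and 2 to 3, then 7, 8, 9, 14, 15)

Steps most likely to fail

Step 5. Oxygen may be transferred to the α-carbon that carries the silyloxymethyl arm instead of the alkyl-bearing one. The oxygen may also walk to C3 or be lost to return pyridine 8, the nitrene may open to unsaturated nitriles, and the acylpyrrole may be photolysed further. The fallback avoids photochemistry and sets out from bromide 3. Alkylation of dilithium acetate (AcOH, 2.1 equiv LiN(iPr)2, THF/DMPU) with 3 would give, after acidification, 16-methylheptadecanoic acid F1. 2,2'-Dipyridyl disulfide and PPh3 would convert it into S-pyridin-2-yl 16-methylheptadecanethioate F2. Separately, commercial 1H-pyrrole-2-carbaldehyde would be reduced with NaBH4 to (1H-pyrrol-2-yl)methanol F3 and silylated at once (TIPSCl, imidazole) to 2-({[tri(propan-2-yl)silyl]oxy}methyl)-1H-pyrrole F4. Deprotonation with EtMgBr would give bromo[2-({[tri(propan-2-yl)silyl]oxy}methyl)pyrrol-1-yl]magnesium F5. Its C-acylation by F2 at the free α-position (toluene, −78 °C; the known 2-ketopyrrole synthesis from 2-pyridyl thioesters) returns to the route at 14.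

Step 2. The second deprotonation may be incomplete or the dianion poorly soluble, the product may transfer a proton to unreacted anion and be alkylated twice, and the basic carbanion may eliminate HBr from 3. The fallback replaces the alkylation by an olefination and sets out from bromide 3. Heating with PPh3 would give (14-methylpentadecyl)triphenylphosphonium bromide F6, and NaN(SiMe3)2 in THF would turn it into triphenyl(14-methylpentadecylidene)phosphorane F7. A Wittig reaction with commercial methyl 6-formylpyridine-2-carboxylate at −78 °C would give methyl 6-[(1Z)-15-methylhexadec-1-en-1-yl]pyridine-2-carboxylate F8, whose double-bond geometry is irrelevant. Hydrogenation (H2, Pd/C, EtOAc) would give methyl 6-(15-methylhexadecyl)pyridine-2-carboxylate F9. Reduction of this picolinate ester with NaBH4 in MeOH returns to the route at 7.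

Step 1. Both ends of the dibromide may couple, and the monobromide may not separate cleanly from the excess of 2. The fallback differentiates the two chain ends from the outset and sets out from Grignard reagent 1. With commercial 12-bromododecan-1-ol the first equivalent of 1 would form bromomagnesium 12-bromododecan-1-olate F10. Further 1 with catalytic Li2CuCl4 would then couple at the C–Br end to give, after work-up, 14-methylpentadecan-1-ol F11. An Appel bromination (CBr4, PPh3, CH2Cl2) returns to the route at 3.

Further compounds
F1 | step 5 | 16-methylheptadecanoic acid | CC(C)CCCCCCCCCCCCCCC(=O)O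
F2 | step 5 | S-pyridin-2-yl 16-methylheptadecanethioate | CC(C)CCCCCCCCCCCCCCC(=O)Sc1ccccn1
F3 | step 5 | (1H-pyrrol-2-yl)methanol | OCc1ccc[nH]1
F4 | step 5 | 2-({[tri(propan-2-yl)silyl]oxy}methyl)-1H-pyrrole | CC(C)[Si](OCc1ccc[nH]1)(C(C)C)C(C)C
F5 | step 5 | bromo[2-({[tri(propan-2-yl)silyl]oxy}methyl)pyrrol-1-yl]magnesium | CC(C)[Si](OCc1cccn1[Mg]Br)(C(C)C)C(C)C
F6 | step 2 | (14-methylpentadecyl)triphenylphosphonium bromide | CC(C)CCCCCCCCCCCCC[P+](c1ccccc1)(c1ccccc1)c1ccccc1.[Br-]
F7 | step 2 | triphenyl(14-methylpentadecylidene)phosphorane | CC(C)CCCCCCCCCCCCC=P(c1ccccc1)(c1ccccc1)c1ccccc1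
F8 | step 2 | methyl 6-[(1Z)-15-methylhexadec-1-en-1-yl]pyridine-2-carboxylate | CC(C)CCCCCCCCCCCC/C=C\c1cccc(C(=O)OC)n1
F9 | step 2 | methyl 6-(15-methylhexadecyl)pyridine-2-carboxylate | CC(C)CCCCCCCCCCCCCCc1cccc(C(=O)OC)n1
F10 | step 1 | bromomagnesium 12-bromododecan-1-olate | BrCCCCCCCCCCCCO[Mg]Br
F11 | step 1 | 14-methylpentadecan-1-ol | CC(C)CCCCCCCCCCCCCO
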